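**Strategy.** Octacosanolide is a 29-membered lactone ring (28 carbons plus the ring oxygen) with no stereocentre and no substituent, so the ring is closed inside the polymethylene chain instead of at the ester. Everything rests on disconnecting the C9–C10 bond (C1 = lactone carbonyl), a plain CH2–CH2 link eight carbons from C1 and remote from the oxygen on C28. The key step is a ring-closing olefin metathesis of the open-chain ester eicos-19-enyl dec-9-enoate: it joins the two inner vinyl carbons as C9=C10 with loss of ethylene, and hydrogenation in the same pot gives the saturated ring. The precursor is built from dec-9-enoic acid, 9-bromononan-1-ol and 11-bromoundec-1-ene.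

Key step: step 3

Remark: the target has no stereocentre; the ring-closed alkene 7 should form as an E/Z mixture and is written without alkene geometry, since both isomers give the same product on hydrogenation.

Step 1
Reactants: 1 dec-9-enoic acid; 2 9-bromononan-1-ol
Product: 3 9-bromononyl dec-9-enoate
Conditions: DCC (1.1 equiv), DMAP (10 mol%), CH2Cl2, 0 °C to rt
Reagents that add atoms: none
Why: Steglich esterification; carbodiimide activation of acid 1 and DMAP acyl transfer to the primary alcohol of 2 should proceed under neutral conditions that leave the primary bromide and the terminal alkene untouched.

Step 2
Reactants: 3 9-bromononyl dec-9-enoate; 4 11-bromoundec-1-ene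
Product: 6 eicos-19-en-1-yl dec-9-enoate, via undec-10-en-1-ylmagnesium bromide 5 (not isolated)
Conditions: 4, Mg turnings, THF, 40 °C; then slow addition of 5 (1.2 equiv) to 3, Li2CuCl4 (3 mol%), NMP (4 equiv), THF, 0 °C; aq. NH4Cl
Reagents that add atoms: none
Why: Copper-catalysed alkyl–alkyl Grignard cross-coupling; the organocopper species formed in the flask should displace the primary bromide of 3 much faster than the Grignard reagent adds to the ester at 0 °C when 5 is added slowly in the presence of NMP, and no stereocentre is formed.

Step 3
Reactants: 6 eicos-19-en-1-yl dec-9-enoate
Product: 8 octacosanolide, via octacos-9-en-28-olide 7 (not isolated)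
Conditions: RuCl2(PCy3)2(=CHPh) (first-generation Grubbs catalyst, 5 mol%), ClCH2CH2Cl (2 mM, slow addition of 6), 50 °C, Ar sparge; concentrate in the same vessel to ca. 50 mM; then H2 (7 bar), NEt3 (10 mol%), 70 °C
Reagents that add atoms: none
Why: Ring-closing olefin metathesis followed by hydrogenation in the same pot: the ruthenium benzylidene exchanges onto one terminal alkene of 6, the resulting alkylidene undergoes intramolecular [2+2] cycloaddition with the other terminal alkene, and the ruthenacyclobutane cycloreverts to the C9=C10 alkene 7 with loss of volatile ethylene, which drives the equilibrium. The closest known reaction type is the metathesis macrocyclisation of ω-alkenyl ω-alkenoates to large-ring lactones, after which H2 converts the spent carbene into a ruthenium hydride that saturates the new alkene (tandem metathesis–hydrogenation). The single ring closed is the 29-membered lactone ring, formed by union of the two vinyl termini at a bond eight carbons from the carbonyl C1 and eighteen methylenes from C28. No stereocentre is created and the E/Z geometry of 7 is erased by the hydrogenation, so no stereocontrol is needed. The selectivity required is cyclisation over acyclic diene metathesis oligomerisation and over double-bond migration; high dilution with slow addition of 6, removal of ethylene, the strain-free ring size and the remoteness of the ester carbonyl from both alkenes (no five- or six-membered chelate to ruthenium) should secure the former, and the first-generation catalyst at moderate temperature should limit the latter.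

**Compound list**

1 | dec-9-enoic acid | C=CCCCCCCCC(=O)O | starting material
2 | 9-bromononan-1-ol | OCCCCCCCCCBr | starting material
3 | 9-bromononyl dec-9-enoate | C=CCCCCCCCC(=O)OCCCCCCCCCBr | intermediate
4 | 11-bromoundec-1-ene | C=CCCCCCCCCCBr | starting material
5 | undec-10-en-1-ylmagnesium bromide | C=CCCCCCCCCC[Mg]Br | intermediate (not isolated)
6 | eicos-19-en-1-yl dec-9-enoate | C=CCCCCCCCC(=O)OCCCCCCCCCCCCCCCCCCC=C | intermediate
7 | octacos-9-en-28-olide (oxacyclononacos-10-en-2-one), E/Z mixture | O=C1CCCCCCCC=CCCCCCCCCCCCCCCCCCCO1 | intermediate (not isolated)
8 | octacosanolide (oxacyclononacosan-2-one) | O=C1CCCCCCCCCCCCCCCCCCCCCCCCCCCO1 | target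

**Total step count:** 3

**Longest linear sequence:** 3 steps (1 or 2 → 3 → 6 → 8)

**Steps most likely to fail**

Step 3 (key step). Intermolecular acyclic diene metathesis may outrun cyclisation. Ruthenium-hydride species may also move the double bonds along the chain before closure, which would lead to ring-contracted homologues, and the in-pot hydrogenation may stall at the low catalyst concentration. The fallback sets out from diene ester 6. Both vinyl groups are cleaved by ozonolysis (O3, CH2Cl2, −78 °C; then Me2S) to the dialdehyde 19-oxononadecyl 9-oxononanoate F1. F1 is cyclised at the same C9–C10 bond by an intramolecular McMurry reductive carbonyl coupling (TiCl3(DME)1.5, Zn–Cu couple, DME, reflux, syringe-pump addition), in which the aldehydes should couple much faster than the ester reacts. This gives octacos-9-en-28-olide 7, here isolated, where the route is rejoined; 7 is then hydrogenated separately (H2 1 bar, Pd/C, EtOAc, rt) to 8.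

Step 2. The Grignard reagent may add to the ester carbonyl of 3 in competition with the copper-catalysed displacement, and Wurtz-type homocoupling during Grignard formation may erode the reagent. The fallback reverses the order of bond formation so that no ester meets the Grignard reagent. It sets out from 9-bromononan-1-ol 2: a first equivalent of 5 converts it into bromomagnesium 9-bromononan-1-olate F2. A second equivalent of 5 couples with F2 (Li2CuCl4 3 mol%, THF, −10 °C to rt; aq. NH4Cl) to give eicos-19-en-1-ol F3. Steglich esterification of F3 with acid 1 (DCC, DMAP, CH2Cl2, rt) then gives 6, where the route is rejoined.

Step 1. O-to-N acyl migration of the carbodiimide-activated acid and slow quaternisation of DMAP by the primary bromide may lower conversion. The fallback sets out from 1 and 2 and makes the ester by acid-catalysed dehydrative (Fischer) esterification with azeotropic removal of water (TsOH·H2O cat., toluene, reflux, Dean–Stark trap). This needs no activating agent and no nucleophilic catalyst and arrives directly at 3, with no new compound on the way.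

**Further compounds**

F1 | step 3 | 19-oxononadecyl 9-oxononanoate | O=CCCCCCCCC(=O)OCCCCCCCCCCCCCCCCCCC=O
F2 | step 2 | bromomagnesium 9-bromononan-1-olate | BrCCCCCCCCCO[Mg]Br
F3 | step 2 | eicos-19-en-1-ol | C=CCCCCCCCCCCCCCCCCCCO
F0 | step 1 | none | none
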